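The readings are simulated for substances that don't exist; scatter was added.

A one-step world, D going to L through the enzyme J and nothing after, rises and stays flat. The delta flask (14 mM D, 1.7 µM J), which is the flask asked about, did not stay flat:

| flask | D | J | remark | time |
|---|---|---|---|---|
| delta | 14 mM | 1.7 µM | the very flask that is asked about, followed so far |  |
| beta | 21 mM | 1.7 µM | run made earlier |  |
| flask | 14 mM | 1.7 µM |  | 2.5 h |

| delta: time / min | delta: L / % | beta: time / min | beta: L / % |
|---|---|---|---|
| 0.667 | 80 | 0.667 | 81 |
| 1.33 | 100 | 1.33 | 96 |
| 3.00 | 92 | 3.00 | 96 |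
| 6.00 | 92 | 6.00 | 95 |
| 12.0 | 84 | 12.0 | 87 |
| 30.0 | 61 | 30.0 | 74 |
| 60.0 | 21 | 60.0 | 46 |

(readings scatter by 2 percentage points)

- a species is counted by the D in it: one G counts as two
- amounts and yields of L count E too
- given per volume of solution although it is solid: E
- what was read earlier has a scatter of 2 percentage points, one standard deviation
- on the list of suspects stand: D + J <-> X; X -> J + L; L -> Z; 2 X -> G; E <-> L

- the best time, 2.5 h at the latest, for L, in min
- the amount of L, in percent of the D charged, at that time

I looked for what held constant. From 3.00 min to 60.0 min the delta readings fell by 0.174 mM min⁻¹ of L, and the beta readings, with 21 mM D, by 0.184 mM min⁻¹, close to it. I took that as [L] held steady in solution by crystals E while it went on to Z, and froze the loss.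

Two times then remained. The filling time, 0.414 min, is the lifetime of D, taken as pseudo-first-order and read from the first delta reading. The emptying time, 80.3 min, is the charge of D over the steady loss. Their ratio is 194. Formation falls to the loss at the filling time times ln(ratio), so I reckoned a peak at 2.18 min with 96.8% of L.

The forecast, from “a zero-order loss that persists”, said 2 min (1.3 min to 2.8 min) and 97% (94% to 99.5%), a slightly earlier time than mine.

The flask peaked at 1.75 min with 96.3%, inside both ranges.

    D + J ⇌ X (K = 26.0 M⁻¹, k = 1.73 × 10⁶ M⁻¹ s⁻¹)
    X → J + L (k = 1310 s⁻¹)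
    L → Z (k = 0.00375 s⁻¹)
    2 X → G (k = 3030 M⁻¹ s⁻¹)
    E ⇌ L, rate k5*(cs5 - [L]) while solid is left; crystals form when [L] > cs5 (solubility = 0.800 mM, k = 0.315 s⁻¹)

At that peak E held nearly all of the L, 90.6% against 96.3%. Taken at the steady loss, that much E comes to 72.8 min of supply, and at 1.25 h the flask held 0% E. With 3.5 mM D, and the filling time and the steady loss held, the emptying time becomes 20.1 min, the ratio 48.4, and the reckoned peak 89.9%; that flask gave 91.4%.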